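## Structural features

Numbering follows the asbestinin skeleton. C1–C10 form the ten-membered carbocycle (C6 ketone, C7 exocyclic methylene C19, C4 octanoate, C3 methyl C20). C1/C10–C14 form the cyclohexane (C11 acetate, C12 methyl C18, C14 side chain C15(C17)–C16).

Four rings share atoms. Cyclohexane A (C1, C10–C14) is cis-fused at C1–C10 to tetrahydrofuran B (O, C2, C1, C10, C9). B and the oxonane C (O, C2–C9) share the C2–O–C9 unit as an 11-oxabicyclo[6.2.1]undecane. Oxepane D (C3–O–C16–C15–C14–C1–C2) ties the quaternary C3 to the C14 side chain.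

There are ten stereocentres: the arrays C4–C3–C2–C1–C14–C15 and C1–C10–C11–C12, plus C9 across the ether. H2 and H9 are cis to each other and anti to H1/H10, so ring A sits on the face of B opposite the six-carbon bridge. The C12 methyl is axial and syn to C9.

Fragile groups: the C4 octanoate is β to the C6 ketone (E1cB loss), the α-methylene ketone is a Michael acceptor, two different esters sit on two secondary alcohols, and C3 is a tertiary ether.

The real difficulty is the oxygen-bridged nine-membered ring C with its cis C2/C9 junction and the fully substituted C3 beside it. The stereocentres of rings A and D can be derived from that bicyclic core once it exists.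

The key step exploits this feature: atoms O, C2, C3, C4, C5, C6 of ring C would form a tetrahydropyran if O were bonded to C6. C6 is then allylic to C7=C8, and C9 lies α to the ring-B carbon C10, which can be a ketone. An oxonium ylide at C9 can therefore shift [2,3] from O–C6 to C8 and turn the six-membered ring into rings B and C at once.

## Logic of the disconnections

**34 ⇒ 33 ⇒ 31 ⇒ 30.** The C6 carbonyl and the C7=C19 methylene are traced back to a C6=C7 alkene carrying C19 as methyl, through the C6 allylic alcohol and the 6,7-epoxide. This keeps the β-acyloxy enone out of the route until the last step. The forward steps must be compatible with two esters, and the epoxide must lose a proton from C19, not from C8.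

**30 ⇒ 28 ⇒ 27.** After removal of the octanoyl group, the C3–O bond of ring D is cut. The C16 hydroxyl of 27 opens a 3,4-epoxide at C3, which closes the oxepane, inverts C3 and frees the C4 hydroxyl in one operation. The gain is that C3 and C4 need no protecting groups. The demand is an epoxide on the face of ring C opposite C1 that survives until this point.

**27 ⇒ 26 ⇒ 25 ⇒ 24 ⇒ 23 ⇒ 22.** These are functional-group steps on ring A: C16–OH from an isopropenyl group (sets C15), the C11 acetate from a C11 ketone by hydride delivery on the convex face, the ketone from the ethyl enol ether C10=C11 (sets C10), and the isopropenyl group from the C15 methyl ketone. The demand is that the axial C12 methyl is not equilibrated while C11 is a ketone.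

**22 ⇒ 19 + 20.** Ring A is cut at C1–C14 and C12–C13 (Diels–Alder). The diene is C1=C10–C11(OEt)=C12 on the bicyclic core, and 20 supplies C13, C14, C15 and C17. C1 and C12 are set by the face and geometry of the diene. C14 is α to a ketone and can be equilibrated.

**19 ⇒ 16 + 18; 16 ⇒ 15; 18 ⇒ 17.** The C10–C11 bond is cut (cross-coupling of the C10 enol triflate with an α-ethoxyalkenyl stannane). The stannane must carry ethoxy and methyl cis, so that the methyl is "outside" in the diene.

**15 ⇒ 13 (key).** The C8–C9 bond is cut and O is reconnected to C6. The bridged rings B and C collapse to a 2,6-cis tetrahydropyran bearing a diazoketone chain on C2 and an isopropenyl group on C6. Only C2 (with the epoxide, which follows from it) must be controlled before the key step. The demand is clean ylide formation at the ring oxygen and [2,3]-shift.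

In one sentence: a copper carbenoid from a tetrahydropyranyl diazoketone forms a bicyclic oxonium ylide whose [2,3]-shift expands the six-membered ether into the 11-oxabicyclo[6.2.1]undecenone. This is not the ring-closing metathesis or Diels–Alder plan that would be drawn first.

**13 ⇒ 11 ⇒ 10 ⇒ 9.** The diazoketone comes from the carboxylate, and the epoxide from the ring alkene C3=C4. Epoxidation must occur anti to the two cis ring substituents.

**9 ⇒ 8 ⇒ 6 + 7.** The C2–C1 bond (acetate enolate addition to the lactone carbonyl) and the C2–H bond (oxocarbenium reduction) are cut. C2 is set from C6.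

**6 ⇒ 5 ⇒ 3 + 4; 3 ⇒ 1 + 2.** The ring alkene C3=C4 is cut by ring-closing metathesis of a methacrylate ester, and the C5–C6 bond by asymmetric allylation of 1. One catalytic asymmetric step provides all absolute stereochemistry.

## Other disconnections considered

**Alternative 1:** This is the plan that comes to mind first. Cut C6=C7 by ring-closing metathesis of an acyclic bis-allylic ether to give the oxonene tetraene A1, then cut C1–C10 and C13–C14 by an intramolecular Diels–Alder reaction of A1 that forms rings A and B. In the linear ether, C2, C3, C4 and C9 would each have to be set by separate auxiliary- or reagent-controlled operations. Closure of a nine-membered ring next to a quaternary carbon needs conformational help from protecting groups. The cycloaddition leaves a C11=C12 alkene whose hydroboration puts oxygen on the wrong face of C11, so a redox inversion follows. The chosen plan derives C9 from C2 inside the rearrangement and needs one stereocentre before the key step.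

**Alternative 2:** Cut C5–C6 and reconnect C3–C8: a Cope ring expansion of the cis-2,3-dialkenyl-7-oxanorbornane A2, itself from a furan Diels–Alder adduct (dearomatization). It would give the bridged oxonadiene with C3(Me)=C4 and a C7 allylsilane, a good match for the C3/C4/C7 functionality. A furan cycloaddition, however, furnishes only one substituted two-carbon bridge. Ring A would have to be annulated on the other bridge, an unactivated and nearly symmetric C1=C10 alkene, with no handle for regio- or enantiocontrol. The [3,3] equilibrium rests only on the balance between oxanorbornane strain and oxonadiene strain. The plan is longer and less certain.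

**Alternative 3:** Cut C6–C7 last: intramolecular Nozaki–Hiyama–Kishi coupling of the iodo-aldehyde A3 would close ring C and deliver the C6 carbinol with the C7 methylene directly. It requires the complete A/B/D tricycle with two side chains placed cis on the tetrahydrofuran in separate steps. It uses a β-silyloxy aldehyde that is prone to elimination. It closes the nine-membered ring end to end under high dilution against the quaternary C3. The ring expansion chosen makes the medium ring from a six-membered ring without an entropic penalty.

Key step: step 9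

Assumptions:
- 1-Ethoxyprop-1-yne (17) is taken as a commercial ynol ether.
- Step 9 is drawn for the (Z)-C6=C7 isomer. The (E) isomer would converge at 33 because steps 21–23 erase the stereochemistry at C6 and C7; for the same reason the configuration at C6/C7 is left open in 31–33.

## Steps

Step 1
Reactants: 1 methacrolein; 2 allyltributylstannane
Product: 3 (S)-2-methylhexa-1,5-dien-3-ol
Conditions: (S)-BINOL (10 mol %), Ti(OiPr)4 (10 mol %), 4 Å MS, CH2Cl2, −20 °C; aq. NaHCO3
Reagents that add atoms: none
Why: Keck asymmetric allylation; the BINOL–titanium complex selects one face of the aldehyde and should set C6 as (S) (the BINOL enantiomer fixes the sense); this centre only relays chirality to C2 and is erased in step 9.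

Step 2
Reactants: 3 (S)-2-methylhexa-1,5-dien-3-ol; 4 methacryloyl chloride
Product: 5 (S)-2-methylhexa-1,5-dien-3-yl 2-methylprop-2-enoate
Conditions: Et3N, DMAP (cat.), CH2Cl2, 0 °C
Reagents that add atoms: none
Why: DMAP-catalysed O-acylation; no stereocentre is touched.

Step 3
Reactants: 5 (S)-2-methylhexa-1,5-dien-3-yl 2-methylprop-2-enoate
Product: 6 (S)-3-methyl-6-(prop-1-en-2-yl)-5,6-dihydro-2H-pyran-2-one
Conditions: Grubbs II (5 mol %), CH2Cl2, 40 °C
Reagents that add atoms: none
Why: Ring-closing metathesis; the catalyst initiates at the terminal allyl alkene and closes the six-membered ring onto the methacrylate, while the isopropenyl group could only give a cyclobutene and stays out.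

Step 4
Reactants: 6 (S)-3-methyl-6-(prop-1-en-2-yl)-5,6-dihydro-2H-pyran-2-one; 7 ethyl bromoacetate
Product: 8 ethyl 2-[(6S)-2-hydroxy-3-methyl-6-(prop-1-en-2-yl)-5,6-dihydro-2H-pyran-2-yl]acetate (lactol, anomer mixture)
Conditions: Zn (activated), THF, 0 °C → rt; H2O
Reagents that add atoms: none
Why: Reformatsky reaction; the zinc enolate should add 1,2 to the lactone carbonyl in preference to conjugate addition, and the tetrahedral adduct is held as the lactol.

Step 5
Reactants: 8 ethyl 2-[(6S)-2-hydroxy-3-methyl-6-(prop-1-en-2-yl)-5,6-dihydro-2H-pyran-2-yl]acetate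
Product: 9 ethyl 2-[(2S,6S)-3-methyl-6-(prop-1-en-2-yl)-5,6-dihydro-2H-pyran-2-yl]acetate (2,6-cis)
Conditions: Et3SiH, BF3·OEt2, CH2Cl2/MeCN, −40 °C
Reagents that add atoms: none
Why: Lewis-acid ionisation to the cyclic oxocarbenium ion and silane reduction (C-glycoside-type reductive deoxygenation); hydride should enter axially at C2 so that the acetate arm ends equatorial and cis to the C6 substituent, which sets C2 from C6.

Step 6
Reactants: 9 ethyl 2-[(2S,6S)-3-methyl-6-(prop-1-en-2-yl)-5,6-dihydro-2H-pyran-2-yl]acetate
Product: 10 ethyl 2-[2,6-cis-3,4-epoxy-3-methyl-6-(prop-1-en-2-yl)tetrahydropyran-2-yl]acetate (epoxide trans to both ring substituents)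
Conditions: mCPBA (1.05 equiv), NaHCO3, CH2Cl2, −20 → 0 °C
Reagents that add atoms: 3-chloroperbenzoic acid (mCPBA), O=C(OO)c1cccc(Cl)c1
Why: Prilezhaev epoxidation; the trisubstituted ring alkene is more electron-rich than the 1,1-disubstituted isopropenyl group, and the peracid should approach the face opposite the two cis substituents at C2 and C6, which sets C3 and C4.

Step 7
Reactants: 10 ethyl 2-[2,6-cis-3,4-epoxy-3-methyl-6-(prop-1-en-2-yl)tetrahydropyran-2-yl]acetate
Product: 11 lithium 2-[2,6-cis-3,4-epoxy-3-methyl-6-(prop-1-en-2-yl)tetrahydropyran-2-yl]acetate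
Conditions: LiOH·H2O (1.1 equiv), THF/MeOH/H2O, 0 °C → rt; concentrate, dry by azeotrope (no acidification)
Reagents that add atoms: lithium hydroxide, [Li+].[OH-]
Why: Ester saponification; base leaves the epoxide intact, and the salt is used as such because the free acid could open the epoxide at C3 to a γ-lactone.

Step 8
Reactants: 11 lithium 2-[2,6-cis-3,4-epoxy-3-methyl-6-(prop-1-en-2-yl)tetrahydropyran-2-yl]acetate
Product: 13 1-diazo-3-[2,6-cis-3,4-epoxy-3-methyl-6-(prop-1-en-2-yl)tetrahydropyran-2-yl]propan-2-one, via mixed isobutyl carbonic anhydride 12 (not isolated)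
Conditions: iBuOCOCl, THF, −15 °C; then TMSCHN2, MeCN, 0 °C → rt
Reagents that add atoms: trimethylsilyldiazomethane, C[Si](C)(C)C=[N+]=[N-]; isobutyl chloroformate, CC(C)COC(Cl)=O (its atoms remain only in 12)
Why: Mixed-anhydride activation and C-acylation of the diazoalkane (Arndt–Eistert-type diazoketone synthesis) under neutral conditions that spare the epoxide.

Step 9
Reactants: 13 1-diazo-3-[2,6-cis-3,4-epoxy-3-methyl-6-(prop-1-en-2-yl)tetrahydropyran-2-yl]propan-2-one
Product: 15 (6Z)-3,4-epoxy-3,7-dimethyl-11-oxabicyclo[6.2.1]undec-6-en-10-one (asbestinin numbering: O bridges C2 and C9, ketone at C10), via bicyclic oxonium ylide 14 (not isolated)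
Conditions: Cu(hfacac)2 (5 mol %), CH2Cl2, reflux, slow addition of 13
Reagents that add atoms: none
Why: Copper-catalysed loss of N2 gives an electrophilic carbenoid at C9 that is captured by a lone pair of the tetrahydropyran oxygen, and the free oxonium ylide 14 then undergoes a concerted [2,3]-sigmatropic shift through a five-membered envelope transition state in which C9 bonds to the isopropenyl CH2 (C8), the allylic O–C6 bond breaks and C6=C7 forms. The closest known reaction type is the catalytic intramolecular oxonium-ylide formation/[2,3]-rearrangement of cyclic allylic ethers to bridged medium-ring ethers. Ring B (a tetrahydrofuran-3-one) closes by 5-exo attack of the ether oxygen on the carbenoid; ring C is not closed end to end but arises by three-atom ring expansion of the six-membered ring (C9, C8 and C7 are inserted between O and C6), so no high dilution is needed. The one new stereocentre, C9, is fixed by C2, because the six-carbon bridge C3–C8 can span the furanone only cis and H9 must therefore be cis to H2; C6, having set C2, disappears. The step needs the [2,3]-shift to win over [1,2]-shift, cyclopropanation of the isopropenyl group, C–H insertion and attack on the epoxide oxygen. The electron-poor hfacac ligands favour ylide formation and release of the metal, O–C6 is the only allylic C–O bond of the ylide because C3/C4 are saturated as the epoxide, and the epoxide oxygen lies on the ring face opposite the diazoketone chain. The alkene is expected mainly as the Z isomer, and its geometry does not matter for the end of the route.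

Step 10
Reactants: 15 (6Z)-3,4-epoxy-3,7-dimethyl-11-oxabicyclo[6.2.1]undec-6-en-10-one
Product: 16 C10 enol triflate of 15 (C1=C10, trifluoromethanesulfonate on C10)
Conditions: KHMDS, PhNTf2, THF, −78 °C
Reagents that add atoms: N-phenylbis(trifluoromethanesulfonimide), O=S(=O)(N(c1ccccc1)S(=O)(=O)C(F)(F)F)C(F)(F)F
Why: Kinetic enolisation and O-triflation; only C1 can be deprotonated, because the C9 enolate would be a strained bridgehead alkene.

Step 11
Reactants: 17 1-ethoxyprop-1-yne
Product: 18 (E)-tributyl(1-ethoxyprop-1-en-1-yl)stannane (ethoxy and methyl cis)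
Conditions: Bu3SnH, Pd(PPh3)4 (2 mol %), THF, 0 °C
Reagents that add atoms: tributyltin hydride, CCCC[SnH](CCCC)CCCC
Why: Palladium-catalysed syn-hydrostannation of an ynol ether; tin should go to the oxygen-bearing carbon and H and Sn add cis, which places ethoxy and methyl on the same side.

Step 12
Reactants: 16 C10 enol triflate of 15; 18 (E)-tributyl(1-ethoxyprop-1-en-1-yl)stannane
Product: 19 diene: 16 with the triflate replaced by a (Z)-1-ethoxyprop-1-en-1-yl group on C10 (C1=C10–C11(OEt)=C12H–CH3)
Conditions: Pd(PPh3)4 (5 mol %), LiCl, CuCl (cat.), THF, 60 °C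
Reagents that add atoms: none
Why: Stille coupling of an enol triflate with an α-alkoxyalkenyl stannane; the alkene geometry is retained, so the C12 methyl sits "outside" in the s-cis diene.

Step 13
Reactants: 19 diene (C1=C10–C11(OEt)=C12H–CH3); 20 methyl vinyl ketone
Product: 22 tricyclic methyl ketone (ring A closed; C11 ethyl enol ether C10=C11; C12 methyl cis to C2; C14 acetyl trans to C2), via endo cycloadduct (14-epimer) 21 (not isolated)
Conditions: 20 (5 equiv), BHT, PhMe, 80 °C; then K2CO3, MeOH, rt
Reagents that add atoms: none
Why: Diels–Alder reaction; the C11 alkoxy group directs the "para" orientation (bonds C12–C13 and C1–C14), the dienophile should add to the diene face away from the six-carbon bridge (sets C1, H1 syn to the bridge), and suprafacial addition places the outside C12 methyl cis to C2; the endo adduct carries the acetyl group cis to C2, and base equilibration through the ketone enolate should move it to the pseudo-equatorial, trans position required at C14.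

Step 14
Reactants: 22 tricyclic methyl ketone
Product: 23 tricyclic isopropenyl enol ether (C14 prop-1-en-2-yl; C10=C11(OEt))
Conditions: Ph3PCH3Br, KOtBu, THF, 0 °C → rt
Reagents that add atoms: methyltriphenylphosphonium bromide, C[P+](c1ccccc1)(c1ccccc1)c1ccccc1.[Br-]
Why: Wittig methylenation of the methyl ketone while C11 is still masked as the enol ether; the basic conditions cannot disturb the thermodynamic C14 configuration.

Step 15
Reactants: 23 tricyclic isopropenyl enol ether
Product: 24 tricyclic C11 ketone (cis A/B fusion, C12 methyl axial)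
Conditions: 0.05 M aq. oxalic acid, THF, 0 °C
Reagents that add atoms: water, O
Why: Acid hydrolysis of the enol ether; protonation at C10 from the convex face gives the cis ring fusion (kinetically and thermodynamically preferred), while dilute acid at 0 °C should spare the epoxide, whose C3 cation is destabilised by the adjacent C2–O bond, and should limit enolisation toward C12.

Step 16
Reactants: 24 tricyclic C11 ketone
Product: 25 tricyclic C11 alcohol (OH cis to the C12 methyl and to C9)
Conditions: L-Selectride, THF, −78 °C; aq. NH4Cl
Reagents that add atoms: none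
Why: Bulky hydride reduction; hydride should attack the convex face, anti to the axial C12 methyl, and the low temperature avoids epimerisation at C12.

Step 17
Reactants: 25 tricyclic C11 alcohol
Product: 26 tricyclic C11 acetate
Conditions: Ac2O, pyridine, DMAP (cat.), CH2Cl2, rt
Reagents that add atoms: acetic anhydride, CC(=O)OC(C)=O
Why: Acetylation of the only hydroxyl group.

Step 18
Reactants: 26 tricyclic C11 acetate
Product: 27 tricyclic primary alcohol (C14 side chain CH(CH3)CH2OH, C15 as in the target)
Conditions: 9-BBN, THF, 0 °C → rt; then H2O2, pH 7 buffer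
Reagents that add atoms: hydrogen peroxide, OO
Why: Hydroboration–oxidation; 9-BBN should select the 1,1-disubstituted alkene over the trisubstituted C6=C7 alkene and leave ester and epoxide alone, and C15 is expected to be set by substrate control (boron adds anti to the C1 side in the conformer with H14 eclipsing the alkene); this selectivity is uncertain.

Step 19
Reactants: 27 tricyclic primary alcohol
Product: 28 tetracyclic C4 alcohol (oxepane ring D closed, C11 acetate, C6=C7 alkene)
Conditions: CSA (0.1 equiv), CH2Cl2, 0 °C → rt
Reagents that add atoms: none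
Why: Acid-catalysed intramolecular epoxide opening (7-exo attack at the tertiary carbon); the C16 hydroxyl can reach C3 only from the face of C1, which is anti to the epoxide oxygen, so C3 is inverted to the target configuration and the C4 hydroxyl is released with retention.

Step 20
Reactants: 28 tetracyclic C4 alcohol; 29 octanoyl chloride
Product: 30 tetracyclic C4 octanoate
Conditions: pyridine, DMAP (cat.), CH2Cl2, 0 °C → rt
Reagents that add atoms: none
Why: Acylation of the only free hydroxyl; the C11 acetate is already in place, which differentiates the two esters.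

Step 21
Reactants: 30 tetracyclic C4 octanoate
Product: 31 6,7-epoxide of 30
Conditions: mCPBA, NaHCO3, CH2Cl2, 0 °C
Reagents that add atoms: 3-chloroperbenzoic acid (mCPBA), O=C(OO)c1cccc(Cl)c1
Why: Prilezhaev epoxidation of the only remaining alkene; either face serves, since C6 and C7 become sp2 in the target.

Step 22
Reactants: 31 6,7-epoxide of 30
Product: 33 C6 allylic alcohol with C7 exocyclic methylene, via C6 trimethylsilyl ether 32 (not isolated)
Conditions: TMSOTf, 2,6-lutidine, PhMe, −78 °C; DBU, rt; then aq. citric acid, THF
Reagents that add atoms: trimethylsilyl trifluoromethanesulfonate, C[Si](C)(C)OS(=O)(=O)C(F)(F)F (silicon remains only in 32)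
Why: Silyl-triflate-promoted isomerisation of an epoxide to an allylic silyl ether; the tertiary C7–O bond ionises and the base should remove a proton from the least hindered C19 methyl to give the exocyclic alkene, and the ester groups tolerate the conditions.

Step 23
Reactants: 33 C6 allylic alcohol with C7 exocyclic methylene
Product: 34 Asbestinin 16
Conditions: Dess–Martin periodinane, NaHCO3, CH2Cl2, 0 °C
Reagents that add atoms: none
Why: Dess–Martin oxidation of the allylic alcohol under buffered, non-basic conditions, chosen to avoid β-elimination of the C4 octanoate and isomerisation of the α-methylene ketone.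

## Compound list

1 | methacrolein | C=C(C)C=O | starting material
2 | allyltributylstannane | C=CC[Sn](CCCC)(CCCC)CCCC | starting material
3 | (S)-2-methylhexa-1,5-dien-3-ol | C=C(C)[C@@H](O)CC=C | intermediate
4 | methacryloyl chloride | C=C(C)C(Cl)=O | starting material
5 | (S)-2-methylhexa-1,5-dien-3-yl 2-methylprop-2-enoate | C=C(C)C(=O)O[C@H](C(C)=C)CC=C | intermediate
6 | (S)-3-methyl-6-(prop-1-en-2-yl)-5,6-dihydro-2H-pyran-2-one | CC1=CC[C@@H](C(C)=C)OC1=O | intermediate
7 | ethyl bromoacetate | BrCC(=O)OCC | starting material
8 | ethyl 2-[(6S)-2-hydroxy-3-methyl-6-(prop-1-en-2-yl)-5,6-dihydro-2H-pyran-2-yl]acetate (anomer mixture) | CCOC(=O)CC1(O)O[C@H](C(C)=C)CC=C1C | intermediate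
9 | ethyl 2-[(2S,6S)-3-methyl-6-(prop-1-en-2-yl)-5,6-dihydro-2H-pyran-2-yl]acetate | CCOC(=O)C[C@@H]1O[C@H](C(C)=C)CC=C1C | intermediate
10 | ethyl 2-[2,6-cis-3,4-epoxy-3-methyl-6-(prop-1-en-2-yl)tetrahydropyran-2-yl]acetate (epoxide trans to both substituents) | CCOC(=O)C[C@@H]1O[C@H](C(C)=C)C[C@H]2O[C@@]12C | intermediate
11 | lithium salt of the acid of 10 | [Li+].[O-]C(=O)C[C@@H]1O[C@H](C(C)=C)C[C@H]2O[C@@]12C | intermediate
12 | mixed isobutyl carbonic anhydride of the acid of 10 | CC(C)COC(=O)OC(=O)C[C@@H]1O[C@H](C(C)=C)C[C@H]2O[C@@]12C | intermediate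
13 | 1-diazo-3-[2,6-cis-3,4-epoxy-3-methyl-6-(prop-1-en-2-yl)tetrahydropyran-2-yl]propan-2-one | [N-]=[N+]=CC(=O)C[C@@H]1O[C@H](C(C)=C)C[C@H]2O[C@@]12C | intermediate
14 | bicyclic oxonium ylide (furanone fused at O–C2 of the tetrahydropyran) | O=C1C[C@@H]2[O+]([CH-]1)[C@H](C(C)=C)C[C@H]3O[C@@]23C | intermediate
15 | (6Z)-3,4-epoxy-3,7-dimethyl-11-oxabicyclo[6.2.1]undec-6-en-10-one (asbestinin numbering) | C/C1=C/C[C@H]2O[C@@]2(C)[C@@H]3CC(=O)[C@H](C1)O3 | intermediate
16 | C10 enol triflate of 15 (C1=C10) | C/C1=C/C[C@H]2O[C@@]2(C)[C@@H]3C=C(OS(=O)(=O)C(F)(F)F)[C@H](C1)O3 | intermediate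
17 | 1-ethoxyprop-1-yne | CCOC#CC | starting material
18 | (E)-tributyl(1-ethoxyprop-1-en-1-yl)stannane (ethoxy and methyl cis) | CCO/C(=C\C)[Sn](CCCC)(CCCC)CCCC | intermediate
19 | diene: C10-[(Z)-1-ethoxyprop-1-enyl] derivative of the bicyclic core (C1=C10–C11(OEt)=C12) | C/C1=C/C[C@H]2O[C@@]2(C)[C@@H]3C=C(/C(OCC)=C/C)[C@H](C1)O3 | intermediate
20 | methyl vinyl ketone (but-3-en-2-one) | C=CC(C)=O | starting material
21 | endo Diels–Alder adduct (14-epimer of 22, acetyl cis to C2) | C/C1=C/C[C@H]2O[C@@]2(C)[C@@H]3[C@H]4[C@@H](C(C)=O)C[C@@H](C)C(OCC)=C4[C@H](C1)O3 | intermediate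
22 | tricyclic methyl ketone (C14 acetyl trans to C2, C10=C11 ethyl enol ether, 3,4-epoxide) | C/C1=C/C[C@H]2O[C@@]2(C)[C@@H]3[C@H]4[C@H](C(C)=O)C[C@@H](C)C(OCC)=C4[C@H](C1)O3 | intermediate
23 | tricyclic isopropenyl enol ether | C/C1=C/C[C@H]2O[C@@]2(C)[C@@H]3[C@H]4[C@H](C(C)=C)C[C@@H](C)C(OCC)=C4[C@H](C1)O3 | intermediate
24 | tricyclic C11 ketone | C/C1=C/C[C@H]2O[C@@]2(C)[C@@H]3[C@H]4[C@H](C(C)=C)C[C@@H](C)C(=O)[C@H]4[C@H](C1)O3 | intermediate
25 | tricyclic C11 alcohol | C/C1=C/C[C@H]2O[C@@]2(C)[C@@H]3[C@H]4[C@H](C(C)=C)C[C@@H](C)[C@@H](O)[C@H]4[C@H](C1)O3 | intermediate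
26 | tricyclic C11 acetate | C/C1=C/C[C@H]2O[C@@]2(C)[C@@H]3[C@H]4[C@H](C(C)=C)C[C@@H](C)[C@@H](OC(C)=O)[C@H]4[C@H](C1)O3 | intermediate
27 | tricyclic primary alcohol (C16–OH, 3,4-epoxide, C11 acetate) | C/C1=C/C[C@H]2O[C@@]2(C)[C@@H]3[C@H]4[C@H]([C@@H](C)CO)C[C@@H](C)[C@@H](OC(C)=O)[C@H]4[C@H](C1)O3 | intermediate
28 | tetracyclic C4 alcohol (rings A–D, C6=C7 Z-alkene, C11 acetate) | C/C1=C/C[C@@H](O)[C@]2(C)OC[C@H](C)[C@@H]3C[C@@H](C)[C@@H](OC(C)=O)[C@H]4[C@H](C1)O[C@H]2[C@@H]34 | intermediate
29 | octanoyl chloride | CCCCCCCC(Cl)=O | starting material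
30 | tetracyclic C4 octanoate | C/C1=C/C[C@@H](OC(=O)CCCCCCC)[C@]2(C)OC[C@H](C)[C@@H]3C[C@@H](C)[C@@H](OC(C)=O)[C@H]4[C@H](C1)O[C@H]2[C@@H]34 | intermediate
31 | 6,7-epoxide of 30 (C6/C7 configuration open) | CC12OC1C[C@@H](OC(=O)CCCCCCC)[C@]3(C)OC[C@H](C)[C@@H]4C[C@@H](C)[C@@H](OC(C)=O)[C@H]5[C@H](C2)O[C@H]3[C@@H]45 | intermediate
32 | C6 trimethylsilyl ether with C7 exocyclic methylene (C6 configuration open) | C=C1C(O[Si](C)(C)C)C[C@@H](OC(=O)CCCCCCC)[C@]2(C)OC[C@H](C)[C@@H]3C[C@@H](C)[C@@H](OC(C)=O)[C@H]4[C@H](C1)O[C@H]2[C@@H]34 | intermediate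
33 | C6 allylic alcohol with C7 exocyclic methylene (C6 configuration open) | C=C1C(O)C[C@@H](OC(=O)CCCCCCC)[C@]2(C)OC[C@H](C)[C@@H]3C[C@@H](C)[C@@H](OC(C)=O)[C@H]4[C@H](C1)O[C@H]2[C@@H]34 | intermediate
34 | Asbestinin 16 | C=C1C[C@@H]2O[C@H]3[C@H]4[C@@H](C[C@@H](C)[C@@H](OC(C)=O)[C@H]42)[C@@H](C)CO[C@@]3(C)[C@H](OC(=O)CCCCCCC)CC1=O | target

## Step count and least certain steps

Total step count: 23. Longest linear sequence: 22 steps (steps 1–10 and 12–23, from methacrolein 1). Step 11 is a one-step branch that supplies the stannane 18.

**Step 9 (key step).** The carbenoid from 13 is unstabilised and very electrophilic. Ylide formation at the ring oxygen may therefore lose to cyclopropanation of the isopropenyl group, C–H insertion, carbene dimerisation or capture by the epoxide oxygen, and the ylide may partly undergo a [1,2]-shift.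

Fallback: set out from 11 with an acceptor/acceptor carbenoid, which forms ylides more selectively.
- Activation of 11 with carbonyldiimidazole and reaction with magnesium monoallyl malonate should give the allyl β-keto ester F1.
- Diazo transfer (p-acetamidobenzenesulfonyl azide, Et3N) should give the diazo keto ester F2.
- Rh2(OAc)4 should then effect the same ylide formation and [2,3] ring expansion to the bicyclic allyl β-keto ester F3, with the ester on C9.
- Pd(PPh3)4 and morpholine remove the allyl ester with decarboxylation. Protonation at C9 can only give the cis-bridged ketone, so the route is rejoined at 15.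

**Step 15.** The acid needed to hydrolyse the tetrasubstituted enol ether may also open the 3,4-epoxide (by water or transannularly), and the new C11 ketone may enolise toward C12 and lose the axial methyl configuration.

Fallback: reorder so that the acid step is the one that consumes the epoxide productively. Set out from 23.
- 9-BBN hydroboration of the isopropenyl group gives the primary alcohol F4, with enol ether and epoxide intact.
- CSA in wet CH2Cl2 then closes ring D by epoxide opening and hydrolyses the enol ether in the same operation, giving the tetracyclic keto alcohol F5.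
- Octanoylation of the C4 hydroxyl gives the keto octanoate F6.
- L-Selectride at −78 °C gives the C11 alcohol F7.
- Acetylation rejoins the route at 30.

**Step 18.** Facial selectivity at C15 may be poor, because the isopropenyl group rotates freely and the nearest stereocentres bias its two faces only weakly.

Fallback: let a catalyst fix C15, not the substrate. Set out from 22.
- Kinetic enolisation toward the methyl group and triflation (KHMDS, PhNTf2) gives the vinyl triflate F8.
- Palladium-catalysed methoxycarbonylation (CO, MeOH, Et3N) gives the α-substituted acrylate F9.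
- Enantioface-selective hydrogenation with a chiral Rh or Ru bisphosphine catalyst, which binds through the ester and ignores the other alkenes, gives the saturated ester F10.
- DIBAL-H reduction gives the primary alcohol F4, which is carried through F5, F6 and F7 as described for step 15 and rejoins the route at 30.

**Step 19.** Ionisation of the epoxide at C3 may be faster than seven-membered ring closure. That would lead to transannular capture by the C6=C7 alkene or to elimination toward C20.

Fallback: form the other C–O bond of the ether (C16–O in place of C3–O). Set out from 26.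
- Aqueous acid (HClO4, THF/H2O) with water in large excess opens the epoxide at C3 with inversion, giving the trans-diol F11.
- The secondary C4 hydroxyl is octanoylated selectively, giving the hydroxy octanoate F12.
- Hydroboration–oxidation of the isopropenyl group gives the diol monoester F13.
- Tf2O and 2,6-lutidine convert the primary alcohol into a triflate that the tertiary C3 hydroxyl displaces in situ. This closes the oxepane and rejoins the route at 30.

## Further compounds

F1 | step 9 | allyl 4-[2,6-cis-3,4-epoxy-3-methyl-6-(prop-1-en-2-yl)tetrahydropyran-2-yl]-3-oxobutanoate | C=CCOC(=O)CC(=O)C[C@@H]1O[C@H](C(C)=C)C[C@H]2O[C@@]12C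
F2 | step 9 | allyl 2-diazo-4-[2,6-cis-3,4-epoxy-3-methyl-6-(prop-1-en-2-yl)tetrahydropyran-2-yl]-3-oxobutanoate | C=CCOC(=O)C(=[N+]=[N-])C(=O)C[C@@H]1O[C@H](C(C)=C)C[C@H]2O[C@@]12C
F3 | step 9 | allyl ester of the C9-carboxylic acid of 15 (bicyclic β-keto ester) | C/C1=C/C[C@H]2O[C@@]2(C)[C@@H]3CC(=O)[C@@](C1)(C(=O)OCC=C)O3
F4 | step 15 | tricyclic primary alcohol with C10=C11 ethyl enol ether and 3,4-epoxide | C/C1=C/C[C@H]2O[C@@]2(C)[C@@H]3[C@H]4[C@H]([C@@H](C)CO)C[C@@H](C)C(OCC)=C4[C@H](C1)O3
F5 | step 15 | tetracyclic C11 ketone with free C4 hydroxyl | C/C1=C/C[C@@H](O)[C@]2(C)OC[C@H](C)[C@@H]3C[C@@H](C)C(=O)[C@H]4[C@H](C1)O[C@H]2[C@@H]34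
F6 | step 15 | tetracyclic C11 ketone C4 octanoate | C/C1=C/C[C@@H](OC(=O)CCCCCCC)[C@]2(C)OC[C@H](C)[C@@H]3C[C@@H](C)C(=O)[C@H]4[C@H](C1)O[C@H]2[C@@H]34
F7 | step 15 | tetracyclic C11 alcohol C4 octanoate | C/C1=C/C[C@@H](OC(=O)CCCCCCC)[C@]2(C)OC[C@H](C)[C@@H]3C[C@@H](C)[C@@H](O)[C@H]4[C@H](C1)O[C@H]2[C@@H]34
F8 | step 18 | vinyl triflate of 22 (C15(OTf)=CH2) | C/C1=C/C[C@H]2O[C@@]2(C)[C@@H]3[C@H]4[C@H](C(=C)OS(=O)(=O)C(F)(F)F)C[C@@H](C)C(OCC)=C4[C@H](C1)O3
F9 | step 18 | methyl acrylate at C14 (C15(=CH2)CO2Me) | C/C1=C/C[C@H]2O[C@@]2(C)[C@@H]3[C@H]4[C@H](C(=C)C(=O)OC)C[C@@H](C)C(OCC)=C4[C@H](C1)O3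
F10 | step 18 | methyl 2-substituted propanoate at C14 (C15 as in the target) | C/C1=C/C[C@H]2O[C@@]2(C)[C@@H]3[C@H]4[C@H]([C@@H](C)C(=O)OC)C[C@@H](C)C(OCC)=C4[C@H](C1)O3
F11 | step 19 | tricyclic 3,4-trans-diol (C11 acetate, C14 isopropenyl) | C/C1=C/C[C@@H](O)[C@](C)(O)[C@@H]2[C@H]3[C@H](C(C)=C)C[C@@H](C)[C@@H](OC(C)=O)[C@H]3[C@H](C1)O2
F12 | step 19 | tricyclic C4 octanoate with free tertiary C3 hydroxyl | C/C1=C/C[C@@H](OC(=O)CCCCCCC)[C@](C)(O)[C@@H]2[C@H]3[C@H](C(C)=C)C[C@@H](C)[C@@H](OC(C)=O)[C@H]3[C@H](C1)O2
F13 | step 19 | tricyclic C4 octanoate with C3 and C16 hydroxyls | C/C1=C/C[C@@H](OC(=O)CCCCCCC)[C@](C)(O)[C@@H]2[C@H]3[C@H]([C@@H](C)CO)C[C@@H](C)[C@@H](OC(C)=O)[C@H]3[C@H](C1)O2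
A1 | alternative 1 | 2,9-cis-oxon-6-ene tetraene (C2 enone dienophile, C9 diene, C3/C4 bis-triethylsilyl ethers) | CC(=O)/C=C/[C@@H]1O[C@H](/C=C/C(C)=C)C/C(C)=C\C[C@@H](O[Si](CC)(CC)CC)[C@]1(C)O[Si](CC)(CC)CC
A2 | alternative 2 | cis-exo-2,3-dialkenyl-7-oxanorbornane with ring A exo-fused (C3 methyl and vinyl, C8 2-(trimethylsilylmethyl)vinyl) | C=C(C[Si](C)(C)C)[C@@H]1[C@@H]2O[C@H]([C@]1(C)C=C)[C@H]3[C@H](C(C)=C)C[C@@H](C)[C@@H](OC(C)=O)[C@H]32
A3 | alternative 3 | A/B/D tricyclic iodo-aldehyde (C6 aldehyde, C7 vinyl iodide, C4 TBS ether) | O=CC[C@@H](O[Si](C)(C)C(C)(C)C)[C@]2(C)OC[C@H](C)[C@@H]3C[C@@H](C)[C@@H](OC(C)=O)[C@H]4[C@H](CC(I)=C)O[C@H]2[C@@H]34
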